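**Retrosynthetic overview**
- Last bond: C7'–C8' (sp2–sp2), by Suzuki union of a C30 polyenyl triflate with a C10 (S)-alkenyl boronate.
- The C30 triflate comes from an enol acetate, made from commercial β-apo-8'-carotenal by an acylative 1,20-elimination: a C–O bond forms at O-8', H-4 is lost, and all ten C=C shift into the retro-dehydro array.
- The C10 boronate comes from (S)-2,2,6-trimethylcyclohexanone by boron-Wittig olefination; the stereocentre is set by catalytic enantioselective protonation of the silyl enol ether of the cheap racemic ketone.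
- Rings: neither six-membered ring is built; both are bought intact (in the apo-carotenal and in the ketone), so there is no ring-forming order.

Assumption: (R)-BINAP·AgF gives the (S)-ketone in step 4; if the sense of induction is the opposite, (S)-BINAP is used and nothing else changes.

Step 1
Reactants: 1 (all-E)-β-apo-8'-carotenal
Product: 3 (all-E)-4,5-didehydro-8',5-retro-8'-apo-β-caroten-8'-yl acetate, via gem-diacetate acylal 2 (not isolated)
Conditions: Ac2O (5 equiv), Sc(OTf)3 (2 mol %), CH2Cl2, −20 → 0 °C, Ar, dark; then 2,6-lutidine (3 equiv), 0 → 25 °C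
Reagents that add atoms: acetic anhydride, CC(=O)OC(C)=O
Why: Proposed new method: a remote (1,20) acylative enolisation, in which Sc(OTf)3 activates Ac2O so that the vinylogous aldehyde oxygen is acetylated (new C–O bond, acylal 2 as resting state), the resulting 8'-acetoxy-polyenylium ion is delocalised down to C-5 and sheds H-4, which moves every chain C=C by one position and gives the ring C4=C5 and the exocyclic 6E bond (thermodynamic, as in anhydroretinol) with 8'E from the s-trans enal; the closest known reactions are the acylal-to-1-acetoxy-1,3-diene elimination of enals and the retinol or retinyl acetate to anhydroretinol 1,12-elimination, here extended to a substrate class where it has not been shown.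

Step 2
Reactants: 3 (all-E)-4,5-didehydro-8',5-retro-8'-apo-β-caroten-8'-yl acetate
Product: 5 (all-E)-4,5-didehydro-8',5-retro-8'-apo-β-caroten-8'-yl trifluoromethanesulfonate, via lithium polyenolate 4 (not isolated)
Conditions: MeLi (2.1 equiv), THF, −78 °C, 30 min; then Comins' reagent (1.5 equiv), −78 → −20 °C; cold filtration through Et3N-washed alumina, used at once
Reagents that add atoms: Comins' reagent [N-(5-chloropyridin-2-yl)-1,1,1-trifluoro-N-(trifluoromethylsulfonyl)methanesulfonamide], Clc1ccc(nc1)N(S(=O)(=O)C(F)(F)F)S(=O)(=O)C(F)(F)F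
Why: House-type cleavage of an enol acetate by methyllithium regenerates the lithium enolate regio- and stereospecifically, and O-triflation with an N-aryl triflimide fixes the retro array as the (8'E)-alkenyl triflate with no proton source present that could scramble the double bonds.

Step 3
Reactants: 6 (±)-2,2,6-trimethylcyclohexanone
Product: 8 trimethyl[(2,6,6-trimethylcyclohex-1-en-1-yl)oxy]silane, via lithium enolate 7 (not isolated)
Conditions: LiN(i-Pr)2 (LDA, 1.1 equiv), THF, −78 → 0 °C; Me3SiCl (1.3 equiv), −78 → 25 °C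
Reagents that add atoms: chlorotrimethylsilane, C[Si](C)(C)Cl
Why: Enolate O-silylation; C-2 is quaternary, so deprotonation can only occur at C-6 and a single silyl enol ether forms, which erases the racemic stereocentre.

Step 4
Reactants: 8 trimethyl[(2,6,6-trimethylcyclohex-1-en-1-yl)oxy]silane
Product: 9 (S)-2,2,6-trimethylcyclohexanone
Conditions: AgF (6 mol %), (R)-BINAP (6.6 mol %), MeOH (5 equiv), DMF/CH2Cl2, −30 °C
Reagents that add atoms: none
Why: Catalytic enantioselective protonation of a silyl enolate, in which fluoride-induced desilylation gives a BINAP-ligated silver enolate that methanol protonates at C-6 on one face, setting the only stereocentre of the target (C-5', S).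

Step 5
Reactants: 9 (S)-2,2,6-trimethylcyclohexanone
Product: 11 (S,E)-4,4,5,5-tetramethyl-2-[(2,2,6-trimethylcyclohexylidene)methyl]-1,3,2-dioxaborolane, via lithium alkoxide adduct 10 (not isolated)
Conditions: CH2(Bpin)2 (1.4 equiv), lithium 2,2,6,6-tetramethylpiperidide (LiTMP, 1.3 equiv), THF, 0 °C, 10 min; then 9, −78 → 25 °C
Reagents that add atoms: bis[(pinacolato)boryl]methane, CC1(C)OB(CB2OC(C)(C)C(C)(C)O2)OC1(C)C
Why: Boron-Wittig olefination, in which the weakly basic α,α-diboryl carbanion adds to the hindered carbonyl without enolising it (C-6 stays S) and syn B–O elimination leaves the surviving Bpin anti to the quaternary C-2 side, giving the E alkene with boron cis to the CHMe carbon.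

Step 6
Reactants: 5 (all-E)-4,5-didehydro-8',5-retro-8'-apo-β-caroten-8'-yl trifluoromethanesulfonate and 11 (S,E)-4,4,5,5-tetramethyl-2-[(2,2,6-trimethylcyclohexylidene)methyl]-1,3,2-dioxaborolane
Product: 12 (5'S,6E,6'E)-4,5'-retro-β,β-carotene (all-E chain), the target CNP0257724.1
Conditions: Pd(OAc)2 (5 mol %), SPhos (10 mol %), K3PO4 (3 M aq., 3 equiv), THF, 25 °C, Ar, dark; crystallisation of the all-E isomer
Reagents that add atoms: none
Why: Suzuki–Miyaura sp2–sp2 coupling is stereoretentive at both partners, so the (8'E)-triflate and the (E)-boronate give the 6'E,8'E diene, and the allylic, non-acidic C-5' centre is untouched.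

**Compound list**
1 | (all-E)-β-apo-8'-carotenal [(2E,4E,6E,8E,10E,12E,14E,16E)-2,6,11,15-tetramethyl-17-(2,6,6-trimethylcyclohex-1-en-1-yl)heptadeca-2,4,6,8,10,12,14,16-octaenal] | CC1=C(/C=C/C(C)=C/C=C/C(C)=C/C=C/C=C(C)/C=C/C=C(C)/C=O)C(C)(C)CCC1 | starting material
2 | 8',8'-diacetate (acylal) of 1 | CC1=C(/C=C/C(C)=C/C=C/C(C)=C/C=C/C=C(C)/C=C/C=C(C)/C(OC(C)=O)OC(C)=O)C(C)(C)CCC1 | intermediate
3 | (all-E)-4,5-didehydro-8',5-retro-8'-apo-β-caroten-8'-yl acetate [(1E,3E,5E,7E,9E,11E,13E,15E,17E)-2,6,11,15-tetramethyl-17-(2,6,6-trimethylcyclohex-2-en-1-ylidene)heptadeca-1,3,5,7,9,11,13,15-octaen-1-yl acetate] | CC1=CCCC(C)(C)\C1=C/C=C(C)/C=C/C=C(C)/C=C/C=C/C(C)=C/C=C/C(C)=C/OC(C)=O | intermediate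
4 | lithium enolate corresponding to 3 (retro-dehydro polyenolate, O-lithiated at C-8') | CC1=CCCC(C)(C)\C1=C/C=C(C)/C=C/C=C(C)/C=C/C=C/C(C)=C/C=C/C(C)=C/[O-].[Li+] | intermediate
5 | (all-E)-4,5-didehydro-8',5-retro-8'-apo-β-caroten-8'-yl trifluoromethanesulfonate | CC1=CCCC(C)(C)\C1=C/C=C(C)/C=C/C=C(C)/C=C/C=C/C(C)=C/C=C/C(C)=C/OS(=O)(=O)C(F)(F)F | intermediate
6 | (±)-2,2,6-trimethylcyclohexanone | CC1CCCC(C)(C)C1=O | starting material
7 | lithium 2,6,6-trimethylcyclohex-1-en-1-olate | [Li+].[O-]C1=C(C)CCCC1(C)C | intermediate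
8 | trimethyl[(2,6,6-trimethylcyclohex-1-en-1-yl)oxy]silane | C[Si](C)(C)OC1=C(C)CCCC1(C)C | intermediate
9 | (S)-2,2,6-trimethylcyclohexanone | O=C1[C@@H](C)CCCC1(C)C | intermediate
10 | lithium (6S)-1-[bis(4,4,5,5-tetramethyl-1,3,2-dioxaborolan-2-yl)methyl]-2,2,6-trimethylcyclohexan-1-olate (carbinol centre unassigned) | [Li+].[O-]C1(C(B2OC(C)(C)C(C)(C)O2)B2OC(C)(C)C(C)(C)O2)[C@@H](C)CCCC1(C)C | intermediate
11 | (S,E)-4,4,5,5-tetramethyl-2-[(2,2,6-trimethylcyclohexylidene)methyl]-1,3,2-dioxaborolane (boron cis to the CHMe carbon) | CC1(C)OB(OC1(C)C)/C=C2\[C@@H](C)CCCC2(C)C | intermediate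
12 | (5'S,6E,6'E)-4,5'-retro-β,β-carotene, all-E chain | CC1=CCCC(C)(C)\C1=C/C=C(C)/C=C/C=C(C)/C=C/C=C/C(C)=C/C=C/C(C)=C/C=C1\[C@@H](C)CCCC1(C)C | target

**Step count and risks**
Total steps: 6. Longest linear sequence: 4 (steps 3, 4, 5, 6); the other branch is steps 1, 2, 6.

The three steps most likely to fail:

Step 1, the proposed new 1,20-acylative elimination. The risks are proton loss from C-18, C-19 or C-20 instead of C-4, and cationic oligomerisation or C-acylation of the electron-rich product. The fallback uses known chemistry, sets out from aldehyde 1 and boronate 11, and comes back at target 12. Iododeboronation of 11 with retention (NaOH, I2, THF/H2O, 0 °C) gives (S,E)-2-(iodomethylidene)-1,1,3-trimethylcyclohexane F1. Lithium–iodine exchange (t-BuLi, 2 equiv, Et2O, −78 °C) gives [(S,E)-(2,2,6-trimethylcyclohexylidene)methyl]lithium F2. 1,2-Addition of F2 to 1 at −78 °C gives (5'S,6'E)-5',8'-dihydro-β,β-caroten-8'-ol F3 as a mixture of 8'-epimers. Acid-catalysed dehydration of the retinol-to-anhydroretinol type (pyridinium p-toluenesulfonate cat., CH2Cl2, 0 °C) then removes water with loss of H-4 and gives 12. This is kept as a fallback only, because the cation also reaches C-6' and can lose H-5', which would give β-carotene and erode the ee.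

Step 2, enolate regeneration and triflation. The risks are attack of methyllithium on the polyene and the lability of an aldehyde-derived polyenyl triflate. The fallback sets out from enol acetate 3 and boronate 11 and comes back at 12. It couples the enol acetate itself by nickel-catalysed C–O activation (Ni(cod)2 10 mol %, PCy3 20 mol %, K3PO4, toluene, 60 °C, Suzuki type), which avoids both the organolithium and the triflate and makes no new compound.

Step 5, the boron-Wittig reaction on a doubly α-branched, epimerisable ketone. The risks are no addition, enolisation with loss of ee, and a poor E/Z ratio. The fallback sets out from ketone 9 and comes back at boronate 11. CeCl3-promoted Peterson methylenation (Me3SiCH2Li, CeCl3, THF, −78 °C) gives (6S)-2,2,6-trimethyl-1-[(trimethylsilyl)methyl]cyclohexan-1-ol F4. Elimination with KH in THF gives (S)-1,1,3-trimethyl-2-methylidenecyclohexane F5. A palladium-catalysed boryl-Heck reaction (Pd2(dba)3, JessePhos, catecholchloroborane, Cy2NMe, LiOTf, PhCF3, 70 °C) gives (S,E)-2-[(2,2,6-trimethylcyclohexylidene)methyl]-1,3,2-benzodioxaborole F6. Exchange with pinacol/Et3N then gives 11.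

**Further compounds**
F1 | step 1 | (S,E)-2-(iodomethylidene)-1,1,3-trimethylcyclohexane | I/C=C1\[C@@H](C)CCCC1(C)C
F2 | step 1 | [(S,E)-(2,2,6-trimethylcyclohexylidene)methyl]lithium | [Li]/C=C1\[C@@H](C)CCCC1(C)C
F3 | step 1 | (5'S,6'E)-5',8'-dihydro-β,β-caroten-8'-ol (8'-epimers) | CC1=C(/C=C/C(C)=C/C=C/C(C)=C/C=C/C=C(C)/C=C/C=C(C)/C(O)/C=C2\[C@@H](C)CCCC2(C)C)C(C)(C)CCC1
F0 | step 2 | none | none
F4 | step 5 | (6S)-2,2,6-trimethyl-1-[(trimethylsilyl)methyl]cyclohexan-1-ol | C[Si](C)(C)CC1(O)[C@@H](C)CCCC1(C)C
F5 | step 5 | (S)-1,1,3-trimethyl-2-methylidenecyclohexane | C=C1[C@@H](C)CCCC1(C)C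
F6 | step 5 | (S,E)-2-[(2,2,6-trimethylcyclohexylidene)methyl]-1,3,2-benzodioxaborole | B1(Oc2ccccc2O1)/C=C3\[C@@H](C)CCCC3(C)C
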